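Follow the fraction of substrate left, not the fraction of target made. The question for each option is what the flask can still give.

| flask | substrate | coupling partner | temperature | remark | time |
|---|---|---|---|---|---|
| Saturday's | 1.5 M | 1.8 M | −20 °C | the very flask that is asked about, followed so far |  |
| Thursday's | 3 M | 1.8 M | −25 °C | run made earlier |  |
| flask | 1.5 M | 1.80 M | −20 °C |  | 4.0 d |

- Saturday's (time / d: target / %, substrate / %): 0.500: 26, 55; 1.04: 46, 33; 1.25: 54, 26; 2.08: 66, 11; 2.50: 67, 8
- Thursday's (time / d: target / %, substrate / %): 0.333: 14, 85; 1.04: 24, 61; 1.67: 37, 43; 3.00: 52, 25; 4.00: 58, 17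

(standard deviation of a reading: 1.5 percentage points)

- target that was removed still counts
- the earlier runs were read with a standard deviation of 1.5 percentage points

- midnight: change nothing and wait 50 h more
- spring: at 4.0 d take out 90% of the target then present, then wait 50 h
- dusk: at 4.0 d raise the temperature by 25 K, then wait 50 h

1. target, in percent of the substrate first charged, at 4.0 d
2. which option adds most target ("none" when 2 percentage points or less is all one gets) (midnight / spring / dusk / none)
3. target present, with what was taken out counted in, in percent of the substrate first charged, after spring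
4. target present, with what was taken out counted in, in percent of the substrate first charged, after dusk

1. Treat the substrate as a first-order decay, like a discharging capacitor: [substrate] over its charge is L = exp(−t/τ). The last reading of Saturday's flask, 8% left at 2.50 d, gives τ = 0.990 d. This is a reading, with its scatter.

2. The bench rule says a decay is over after a few time constants. By 4.0 d you have had 4.04 of them, so L = 1.76%.

3. Late in Saturday's flask, target per substrate used (the selectivity) reads s = 0.728. My own reckoning for target at 4.0 d is therefore s(1 − L) = 71.5%.

4. From Saturday's flask at 4.0 d you can still expect 1.28%. This is the reserve, s times L, the target still to come from free substrate. It is less than the 2 points an option must beat, so on this reckoning midnight falls short.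

5. Here the rule meets its border. At the first reading of Saturday's flask the same ratio is 0.578, lower than late, so s is not a constant along that run. At the last reading, 25.0% of the charge is neither, 19.5 times the reserve, and I leave open whether it returns. Thursday's last reading gives τ = 2.26 d, 2.28 times the value at Saturday's warmer temperature, but Thursday's flask also held twice the substrate, so this factor mixes the two changes. With s held fixed, a shorter τ after heating collects the same reserve sooner, so on this reckoning any larger gain from spring or dusk has to come from the unread share.

6. The forecast gives 72% for now, spring as best, 89% after spring and 73% after dusk. Its ground: “I bet on equilibrium.”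

7. Saturday's flask holds 70.9% at 4.0 d, and the best option is dusk, reaching 76.0%. Midnight and spring each add 1.4 points, so spring ends at 72.3%, 17 points below the forecast. Now plus the reserve makes 72.2%, against spring's 72.3%, while dusk stands above that sum.

    coupling partner ⇌ dormant form (K = 0.582, k = 3.82 × 10⁻⁶ s⁻¹, Ea = 86.0 kJ mol⁻¹, ΔH = 60.0 kJ mol⁻¹)
    intermediate A ⇌ intermediate B (K = 14.0, k = 2.17 × 10⁻⁵ s⁻¹, Ea = 89.0 kJ mol⁻¹, ΔH = −14.0 kJ mol⁻¹)
    substrate + coupling partner ⇌ intermediate A (K = 0.293 M⁻¹, k = 2.99 × 10⁻⁶ M⁻¹ s⁻¹, Ea = 79.0 kJ mol⁻¹, ΔH = −30.0 kJ mol⁻¹)
    substrate → target (k = 8.65 × 10⁻⁶ s⁻¹, Ea = 87.0 kJ mol⁻¹)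
    intermediate B ⇌ intermediate C (K = 33.0, k = 2.44 × 10⁻⁵ s⁻¹, Ea = 79.0 kJ mol⁻¹, ΔH = −75.0 kJ mol⁻¹)
    intermediate A → decomposed reagent (k = 3.65 × 10⁻⁵ s⁻¹, Ea = 91.0 kJ mol⁻¹)
    coupling partner + intermediate A → side product (k = 3.40 × 10⁻⁶ M⁻¹ s⁻¹, Ea = 73.0 kJ mol⁻¹)
    (constants at −20 °C)

8. Take the neighbour kept at −45 °C, 5 times the gap between the two runs below Saturday's temperature. Extrapolating with the same factor per gap and with s from Saturday's flask, my estimate is τ = 61.1 d, L = 93.7% and a reserve of 68.2%. Computed at 4.0 d, that flask holds substrate 94.0% and target 3.13%.

Readings and results are simulated from invented constants, noise included.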